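**Retrosynthetic overview**
- The ten-membered carbocycle is closed last, by ring-closing metathesis at C4=C5, followed by removal of the C15 silyl ether.
- The C8 isobutyrate comes from a Mitsunobu inversion of the C8 alcohol produced by the key step: an intermolecular zinc Barbier allylation (C7–C8 bond) of a furanone aldehyde with a 3-(bromomethyl)butenolide.
- The furanone aldehyde comes from cyclisation of an α'-hydroxy ynone (Weinreb amide plus enyne acetylide); C10 derives from (S)-lactic acid by Seebach alkylation.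
- The bromobutenolide comes from a (Z)-iodoallylic alcohol by carboxylation and lactonisation; C6 is set by Sharpless kinetic resolution of a crotonaldehyde/alkyne adduct.
- Ring order: 3(2H)-furanone first, then the butenolide (which becomes the α-methylene-γ-lactone in the key step), then the ten-membered ring.

Assumption: atoms are located with germacrane numbering (C1 ketone, C2=C3 furanone alkene, C4=C5, C6 lactone carbinol, C7, C8 ester carbinol, C9, C10 quaternary carbon, C11=C13 methylidene, C12 lactone carbonyl, C14 methyl, C15 hydroxymethyl); the target is 4Z,6R,7R,8R,10R. Solutions of LiN(iPr)2, n-BuLi, t-BuLi, iPrMgCl and NaAlH2(OCH2CH2OMe)2 are bought.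

**Fragment A: furanone aldehyde**

Step 1
Reactants: 1 (S)-lactic acid; 2 pivalaldehyde
Product: 3 (2S,5S)-2-tert-butyl-5-methyl-1,3-dioxolan-4-one
Conditions: TsOH·H2O (cat.), H2SO4 (cat.), pentane, reflux, Dean–Stark; recrystallise (pentane/Et2O, −78 °C)
Reagents that add atoms: none
Why: Acid-catalysed acetalisation (Seebach dioxolanone formation) is thermodynamically cis-selective and the cis isomer crystallises, so the new acetal centre (2S) is set by the lactate centre.

Step 2
Reactants: 3 (2S,5S)-2-tert-butyl-5-methyl-1,3-dioxolan-4-one; 4 allyl bromide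
Product: 6 (2S,5R)-2-tert-butyl-5-methyl-5-(prop-2-en-1-yl)-1,3-dioxolan-4-one, via lithium enolate 5 (not isolated)
Conditions: LiN(iPr)2, THF, −78 °C; then 4, −78 → −30 °C
Reagents that add atoms: none
Why: Enolate alkylation with self-regeneration of the stereocentre: the planar enolate is allylated on the face trans to the tert-butyl group, which rebuilds the quaternary centre as 5R (the future C10) with >95:5 selectivity.

Step 3
Reactants: 6 (2S,5R)-2-tert-butyl-5-methyl-5-(prop-2-en-1-yl)-1,3-dioxolan-4-one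
Product: 8 (2S,5R)-2-tert-butyl-5-methyl-5-(2-oxoethyl)-1,3-dioxolan-4-one, via ozonide 7 (not isolated)
Conditions: O3, CH2Cl2, −78 °C; then PPh3, −78 °C → rt
Reagents that add atoms: ozone, [O-][O+]=O
Why: Ozonolysis with reductive work-up cleaves the only alkene to the C8 aldehyde and leaves the acetal and the quaternary centre untouched.

Step 4
Reactants: 8 (2S,5R)-2-tert-butyl-5-methyl-5-(2-oxoethyl)-1,3-dioxolan-4-one
Product: 9 (2S,5R)-2-tert-butyl-5-(2,2-dimethoxyethyl)-5-methyl-1,3-dioxolan-4-one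
Conditions: HC(OMe)3, PPTS (cat.), MeOH, rt
Reagents that add atoms: trimethyl orthoformate, COC(OC)OC; methanol, CO
Why: Acid-catalysed acetalisation with orthoformate as water scavenger masks the aldehyde for the organometallic steps, and the dioxolanone tolerates this mild acid.

Step 5
Reactants: 9 (2S,5R)-2-tert-butyl-5-(2,2-dimethoxyethyl)-5-methyl-1,3-dioxolan-4-one
Product: 10 (2R)-2-hydroxy-N,4,4-trimethoxy-N,2-dimethylbutanamide
Conditions: MeNH(OMe)·HCl, iPrMgCl, THF, −20 → 0 °C; aq. NH4Cl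
Reagents that add atoms: N,O-dimethylhydroxylamine hydrochloride, CNOC.Cl
Why: Weinreb amide formation by aminolysis: ClMgN(OMe)Me opens the activated acetal-ester, the hemiacetal collapses with loss of pivalaldehyde, and the quaternary centre is not involved.

Step 6
Reactants: 11 2-bromoprop-2-en-1-ol
Product: 12 [(2-bromoprop-2-en-1-yl)oxy](tert-butyl)dimethylsilane
Conditions: TBSCl, imidazole, CH2Cl2, 0 °C → rt
Reagents that add atoms: tert-butyldimethylsilyl chloride, CC(C)(C)[Si](C)(C)Cl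
Why: Standard silylation of a primary alcohol protects the future C15 hydroxyl.

Step 7
Reactants: 12 [(2-bromoprop-2-en-1-yl)oxy](tert-butyl)dimethylsilane; 13 ethynyltrimethylsilane
Product: 14 tert-butyl(dimethyl){[2-methylidene-4-(trimethylsilyl)but-3-yn-1-yl]oxy}silane
Conditions: PdCl2(PPh3)2 (3 mol%), CuI (6 mol%), Et3N, THF, 45 °C
Reagents that add atoms: none
Why: Sonogashira coupling of the vinyl bromide with the terminal alkyne builds the C2–C4 enyne.

Step 8
Reactants: 14 tert-butyl(dimethyl){[2-methylidene-4-(trimethylsilyl)but-3-yn-1-yl]oxy}silane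
Product: 15 tert-butyl(dimethyl)[(2-methylidenebut-3-yn-1-yl)oxy]silane
Conditions: K2CO3 (cat.), MeOH, 0 °C → rt
Reagents that add atoms: none
Why: Base-catalysed methanolysis removes the alkynyl silane selectively because the C(sp)–Si bond is far more labile than the alkyl silyl ether.

Step 9
Reactants: 10 (2R)-2-hydroxy-N,4,4-trimethoxy-N,2-dimethylbutanamide; 15 tert-butyl(dimethyl)[(2-methylidenebut-3-yn-1-yl)oxy]silane
Product: 17 (3R)-7-({[tert-butyl(dimethyl)silyl]oxy}methyl)-3-hydroxy-1,1-dimethoxy-3-methyloct-7-en-5-yn-4-one, via lithium acetylide 16 (not isolated)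
Conditions: 15 (3.2 equiv), n-BuLi (3.0 equiv), THF, −78 °C; then 10, −78 → 0 °C; aq. NH4Cl
Reagents that add atoms: none
Why: Weinreb ketone synthesis: one equivalent of acetylide deprotonates the tertiary hydroxyl and a second adds to give a chelated tetrahedral intermediate that releases the ynone only on quench, so over-addition is avoided.

Step 10
Reactants: 17 (3R)-7-({[tert-butyl(dimethyl)silyl]oxy}methyl)-3-hydroxy-1,1-dimethoxy-3-methyloct-7-en-5-yn-4-one
Product: 18 (2R)-5-(3-{[tert-butyl(dimethyl)silyl]oxy}prop-1-en-2-yl)-2-(2,2-dimethoxyethyl)-2-methylfuran-3(2H)-one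
Conditions: (Ph3P)AuNTf2 (2 mol%), CH2Cl2, rt
Reagents that add atoms: none
Why: Gold-catalysed 5-endo-dig hydroalkoxylation (intramolecular oxa-Michael addition) of the tertiary hydroxyl onto the ynone gives the 3(2H)-furanone without touching C10.

Step 11
Reactants: 18 (2R)-5-(3-{[tert-butyl(dimethyl)silyl]oxy}prop-1-en-2-yl)-2-(2,2-dimethoxyethyl)-2-methylfuran-3(2H)-one
Product: 19 [(2R)-5-(3-{[tert-butyl(dimethyl)silyl]oxy}prop-1-en-2-yl)-2-methyl-3-oxo-2,3-dihydrofuran-2-yl]acetaldehyde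
Conditions: PPTS (0.2 equiv), acetone/H2O (9:1), 40 °C; used at once
Reagents that add atoms: water, O
Why: Mild acid-catalysed acetal hydrolysis frees the aldehyde much faster than the primary silyl ether is cleaved, and acidic conditions avoid β-elimination of the furanone oxygen.

**Fragment B: bromobutenolide**

Step 12
Reactants: 20 4-methoxybenzyl alcohol; 21 propargyl bromide
Product: 22 1-methoxy-4-[(prop-2-yn-1-yloxy)methyl]benzene
Conditions: NaH, THF, 0 °C → rt
Reagents that add atoms: none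
Why: Williamson ether synthesis gives an alkyl (not silyl) ether at the future C13 oxygen, which cannot migrate onto the later vinyllithium.

Step 13
Reactants: 22 1-methoxy-4-[(prop-2-yn-1-yloxy)methyl]benzene; 23 (E)-but-2-enal
Product: 25 rac-(5E)-1-[(4-methoxyphenyl)methoxy]hept-5-en-2-yn-4-ol, via lithium acetylide 24 (not isolated)
Conditions: n-BuLi, THF, −78 °C; then 23, −78 °C; aq. NH4Cl
Reagents that add atoms: none
Why: 1,2-Addition of the lithium acetylide to the enal creates the C6 carbinol as a racemate, which is resolved in the next step.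

Step 14
Reactants: 25 rac-(5E)-1-[(4-methoxyphenyl)methoxy]hept-5-en-2-yn-4-ol
Product: 26 (4R,5E)-1-[(4-methoxyphenyl)methoxy]hept-5-en-2-yn-4-ol
Conditions: Ti(OiPr)4 (1.0 equiv), D-(−)-diisopropyl tartrate (1.2 equiv), t-BuOOH (0.6 equiv), 4 Å molecular sieves, CH2Cl2, −20 °C, to about 55% conversion
Reagents that add atoms: none
Why: Sharpless kinetic resolution: with the D-(−)-tartrate the 4S enantiomer is epoxidised at its propenyl group much faster, so the 4R alcohol (the future 6R centre) is recovered in high ee.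

Step 15
Reactants: 26 (4R,5E)-1-[(4-methoxyphenyl)methoxy]hept-5-en-2-yn-4-ol
Product: 28 (2Z,4R,5E)-2-iodo-1-[(4-methoxyphenyl)methoxy]hepta-2,5-dien-4-ol, via cyclic alkenylalanate 27 (not isolated)
Conditions: NaAlH2(OCH2CH2OMe)2 (1.6 equiv), THF, 0 °C → rt; then I2, THF, −78 → 0 °C
Reagents that add atoms: iodine, [I][I]
Why: Hydroxyl-directed trans-hydroalumination of the propargylic alcohol places aluminium on the distal alkyne carbon, and iodinolysis with retention gives the (Z)-3-iodoallylic alcohol.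

Step 16
Reactants: 28 (2Z,4R,5E)-2-iodo-1-[(4-methoxyphenyl)methoxy]hepta-2,5-dien-4-ol
Product: 31 (5R)-3-{[(4-methoxyphenyl)methoxy]methyl}-5-[(1E)-prop-1-en-1-yl]furan-2(5H)-one, via dilithio species 29 (not isolated), via hydroxy acid 30 (not isolated)
Conditions: t-BuLi (3.1 equiv), Et2O, −78 °C; CO2 (g), −78 → 0 °C; then 1 M HCl, rt
Reagents that add atoms: carbon dioxide, O=C=O
Why: Iodine–lithium exchange with retention of alkene geometry, carboxylation and acid-induced lactonisation of the (Z)-γ-hydroxy acid give the butenolide without base or transition metal acting on the sensitive doubly allylic C6 centre.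

Step 17
Reactants: 31 (5R)-3-{[(4-methoxyphenyl)methoxy]methyl}-5-[(1E)-prop-1-en-1-yl]furan-2(5H)-one
Product: 32 (5R)-3-(hydroxymethyl)-5-[(1E)-prop-1-en-1-yl]furan-2(5H)-one
Conditions: DDQ, CH2Cl2/pH 7 buffer (10:1), 0 °C → rt
Reagents that add atoms: none
Why: Oxidative cleavage of the 4-methoxybenzyl ether by DDQ proceeds under buffered neutral conditions that do not enolise the butenolide.

Step 18
Reactants: 32 (5R)-3-(hydroxymethyl)-5-[(1E)-prop-1-en-1-yl]furan-2(5H)-one
Product: 33 (5R)-3-(bromomethyl)-5-[(1E)-prop-1-en-1-yl]furan-2(5H)-one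
Conditions: CBr4, PPh3, CH2Cl2, 0 °C
Reagents that add atoms: carbon tetrabromide, BrC(Br)(Br)Br
Why: Appel bromination converts the primary allylic alcohol into the allylic bromide under neutral conditions.

**Union and endgame**

Step 19
Reactants: 19 [(2R)-5-(3-{[tert-butyl(dimethyl)silyl]oxy}prop-1-en-2-yl)-2-methyl-3-oxo-2,3-dihydrofuran-2-yl]acetaldehyde; 33 (5R)-3-(bromomethyl)-5-[(1E)-prop-1-en-1-yl]furan-2(5H)-one
Product: 35 (4R,5R)-4-{(1S)-2-[(2R)-5-(3-{[tert-butyl(dimethyl)silyl]oxy}prop-1-en-2-yl)-2-methyl-3-oxo-2,3-dihydrofuran-2-yl]-1-hydroxyethyl}-3-methylidene-5-[(1E)-prop-1-en-1-yl]oxolan-2-one, via allylzinc bromide 34 (not isolated)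
Conditions: Zn dust (activated), THF/sat. aq. NH4Cl (2:1), 0 °C → rt
Reagents that add atoms: none
Why: Zinc Barbier carbonyl allylation: the allylzinc reacts at its γ-carbon through a chair Zimmerman–Traxler transition state, anti to the propenyl group (7R, trans lactone) and with the aldehyde chain equatorial (8S), and the alkene shifts to give the α-methylene lactone.

Step 20
Reactants: 35 (4R,5R)-4-{(1S)-2-[(2R)-5-(3-{[tert-butyl(dimethyl)silyl]oxy}prop-1-en-2-yl)-2-methyl-3-oxo-2,3-dihydrofuran-2-yl]-1-hydroxyethyl}-3-methylidene-5-[(1E)-prop-1-en-1-yl]oxolan-2-one; 36 isobutyric acid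
Product: 37 (1R)-2-[(2R)-5-(3-{[tert-butyl(dimethyl)silyl]oxy}prop-1-en-2-yl)-2-methyl-3-oxo-2,3-dihydrofuran-2-yl]-1-{(2R,3R)-4-methylidene-5-oxo-2-[(1E)-prop-1-en-1-yl]oxolan-3-yl}ethyl 2-methylpropanoate
Conditions: PPh3, DIAD, toluene, 0 °C → rt
Reagents that add atoms: none
Why: Mitsunobu esterification: SN2 displacement of the oxyphosphonium by isobutyrate inverts C8 from S to the required R and installs the ester in the same operation.

Step 21
Reactants: 37 (1R)-2-[(2R)-5-(3-{[tert-butyl(dimethyl)silyl]oxy}prop-1-en-2-yl)-2-methyl-3-oxo-2,3-dihydrofuran-2-yl]-1-{(2R,3R)-4-methylidene-5-oxo-2-[(1E)-prop-1-en-1-yl]oxolan-3-yl}ethyl 2-methylpropanoate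
Product: 38 [(2Z,4R,8R,9R,11R)-2-({[tert-butyl(dimethyl)silyl]oxy}methyl)-11-methyl-7-methylidene-6,12-dioxo-5,14-dioxatricyclo[9.2.1.0^{4,8}]tetradeca-1(13),2-dien-9-yl] 2-methylpropanoate (the C15 silyl ether of the target)
Conditions: second-generation Hoveyda–Grubbs catalyst RuCl2(H2IMes)(=CH-C6H4-2-OiPr) (15 mol%, in portions), 1,4-benzoquinone (30 mol%), toluene (1 mM), 90 °C
Reagents that add atoms: none
Why: Ring-closing metathesis: the carbene loads at the propenyl group and closes onto the 1,1-disubstituted alkene, and the bridged ten-membered ring can only hold the Z alkene.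

Step 22
Reactants: 38 (the C15 silyl ether of the target)
Product: 39 [(2Z,4R,8R,9R,11R)-2-(hydroxymethyl)-11-methyl-7-methylidene-6,12-dioxo-5,14-dioxatricyclo[9.2.1.0^{4,8}]tetradeca-1(13),2-dien-9-yl] 2-methylpropanoate (target)
Conditions: HF·pyridine, pyridine/THF, 0 °C → rt
Reagents that add atoms: none
Why: Fluoride-mediated desilylation under mildly acidic conditions frees the C15 alcohol and spares the α-methylene lactone, the isobutyrate and the furanone.

**Compound list**

1 | (S)-lactic acid | C[C@H](O)C(=O)O | starting material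
2 | pivalaldehyde | CC(C)(C)C=O | starting material
3 | (2S,5S)-2-tert-butyl-5-methyl-1,3-dioxolan-4-one | C[C@@H]1O[C@H](C(C)(C)C)OC1=O | intermediate
4 | allyl bromide | C=CCBr | starting material
5 | lithium (2S)-2-tert-butyl-5-methyl-1,3-dioxol-4-olate (lithium enolate of 3, not isolated) | [Li]OC1=C(C)O[C@H](C(C)(C)C)O1 | intermediate
6 | (2S,5R)-2-tert-butyl-5-methyl-5-(prop-2-en-1-yl)-1,3-dioxolan-4-one | C=CC[C@@]1(C)O[C@H](C(C)(C)C)OC1=O | intermediate
7 | (2S,5R)-2-tert-butyl-5-methyl-5-(1,2,4-trioxolan-3-ylmethyl)-1,3-dioxolan-4-one (ozonide, both epimers at the trioxolane carbon, not isolated) | C1(C[C@@]2(C)O[C@H](C(C)(C)C)OC2=O)OCOO1 | intermediate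
8 | (2S,5R)-2-tert-butyl-5-methyl-5-(2-oxoethyl)-1,3-dioxolan-4-one | O=CC[C@@]1(C)O[C@H](C(C)(C)C)OC1=O | intermediate
9 | (2S,5R)-2-tert-butyl-5-(2,2-dimethoxyethyl)-5-methyl-1,3-dioxolan-4-one | COC(OC)C[C@@]1(C)O[C@H](C(C)(C)C)OC1=O | intermediate
10 | (2R)-2-hydroxy-N,4,4-trimethoxy-N,2-dimethylbutanamide | COC(OC)C[C@@](C)(O)C(=O)N(C)OC | intermediate
11 | 2-bromoprop-2-en-1-ol | OCC(Br)=C | starting material
12 | [(2-bromoprop-2-en-1-yl)oxy](tert-butyl)dimethylsilane | C=C(Br)CO[Si](C)(C)C(C)(C)C | intermediate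
13 | ethynyltrimethylsilane | C#C[Si](C)(C)C | starting material
14 | tert-butyl(dimethyl){[2-methylidene-4-(trimethylsilyl)but-3-yn-1-yl]oxy}silane | C=C(CO[Si](C)(C)C(C)(C)C)C#C[Si](C)(C)C | intermediate
15 | tert-butyl(dimethyl)[(2-methylidenebut-3-yn-1-yl)oxy]silane | C=C(CO[Si](C)(C)C(C)(C)C)C#C | intermediate
16 | lithium acetylide of 15 (not isolated) | [Li]C#CC(=C)CO[Si](C)(C)C(C)(C)C | intermediate
17 | (3R)-7-({[tert-butyl(dimethyl)silyl]oxy}methyl)-3-hydroxy-1,1-dimethoxy-3-methyloct-7-en-5-yn-4-one | COC(OC)C[C@@](C)(O)C(=O)C#CC(=C)CO[Si](C)(C)C(C)(C)C | intermediate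
18 | (2R)-5-(3-{[tert-butyl(dimethyl)silyl]oxy}prop-1-en-2-yl)-2-(2,2-dimethoxyethyl)-2-methylfuran-3(2H)-one | COC(OC)C[C@@]1(C)OC(C(=C)CO[Si](C)(C)C(C)(C)C)=CC1=O | intermediate
19 | [(2R)-5-(3-{[tert-butyl(dimethyl)silyl]oxy}prop-1-en-2-yl)-2-methyl-3-oxo-2,3-dihydrofuran-2-yl]acetaldehyde | O=CC[C@@]1(C)OC(C(=C)CO[Si](C)(C)C(C)(C)C)=CC1=O | intermediate
20 | 4-methoxybenzyl alcohol | COc1ccc(CO)cc1 | starting material
21 | propargyl bromide | C#CCBr | starting material
22 | 1-methoxy-4-[(prop-2-yn-1-yloxy)methyl]benzene | C#CCOCc1ccc(OC)cc1 | intermediate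
23 | (E)-but-2-enal (crotonaldehyde) | C/C=C/C=O | starting material
24 | lithium acetylide of 22 (not isolated) | [Li]C#CCOCc1ccc(OC)cc1 | intermediate
25 | rac-(5E)-1-[(4-methoxyphenyl)methoxy]hept-5-en-2-yn-4-ol | C/C=C/C(O)C#CCOCc1ccc(OC)cc1 | intermediate
26 | (4R,5E)-1-[(4-methoxyphenyl)methoxy]hept-5-en-2-yn-4-ol | C/C=C/[C@@H](O)C#CCOCc1ccc(OC)cc1 | intermediate
27 | sodium (5R)-2,2-bis(2-methoxyethoxy)-3-{[(4-methoxyphenyl)methoxy]methyl}-5-[(1E)-prop-1-en-1-yl]-2,5-dihydro-1,2-oxaaluminol-2-uide (cyclic alkenylalanate, not isolated) | [Na+].COCCO[Al-]1(OCCOC)O[C@H](/C=C/C)C=C1COCc1ccc(OC)cc1 | intermediate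
28 | (2Z,4R,5E)-2-iodo-1-[(4-methoxyphenyl)methoxy]hepta-2,5-dien-4-ol | C/C=C/[C@@H](O)/C=C(\I)COCc1ccc(OC)cc1 | intermediate
29 | lithium (2E,4R,5E)-2-lithio-1-[(4-methoxyphenyl)methoxy]hepta-2,5-dien-4-olate (not isolated) | [Li]O[C@H](/C=C/C)/C=C(\[Li])COCc1ccc(OC)cc1 | intermediate
30 | (2Z,4R,5E)-4-hydroxy-2-{[(4-methoxyphenyl)methoxy]methyl}hepta-2,5-dienoic acid (not isolated) | C/C=C/[C@@H](O)/C=C(/COCc1ccc(OC)cc1)C(=O)O | intermediate
31 | (5R)-3-{[(4-methoxyphenyl)methoxy]methyl}-5-[(1E)-prop-1-en-1-yl]furan-2(5H)-one | C/C=C/[C@H]1OC(=O)C(COCc2ccc(OC)cc2)=C1 | intermediate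
32 | (5R)-3-(hydroxymethyl)-5-[(1E)-prop-1-en-1-yl]furan-2(5H)-one | C/C=C/[C@H]1OC(=O)C(CO)=C1 | intermediate
33 | (5R)-3-(bromomethyl)-5-[(1E)-prop-1-en-1-yl]furan-2(5H)-one | C/C=C/[C@H]1OC(=O)C(CBr)=C1 | intermediate
34 | bromo{[(5R)-2-oxo-5-[(1E)-prop-1-en-1-yl]-2,5-dihydrofuran-3-yl]methyl}zinc (not isolated) | Br[Zn]CC1=C[C@@H](/C=C/C)OC1=O | intermediate
35 | (4R,5R)-4-{(1S)-2-[(2R)-5-(3-{[tert-butyl(dimethyl)silyl]oxy}prop-1-en-2-yl)-2-methyl-3-oxo-2,3-dihydrofuran-2-yl]-1-hydroxyethyl}-3-methylidene-5-[(1E)-prop-1-en-1-yl]oxolan-2-one | C=C1C(=O)O[C@H](/C=C/C)[C@H]1[C@@H](O)C[C@@]2(C)OC(C(=C)CO[Si](C)(C)C(C)(C)C)=CC2=O | intermediate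
36 | isobutyric acid | CC(C)C(=O)O | starting material
37 | (1R)-2-[(2R)-5-(3-{[tert-butyl(dimethyl)silyl]oxy}prop-1-en-2-yl)-2-methyl-3-oxo-2,3-dihydrofuran-2-yl]-1-{(2R,3R)-4-methylidene-5-oxo-2-[(1E)-prop-1-en-1-yl]oxolan-3-yl}ethyl 2-methylpropanoate | C=C1C(=O)O[C@H](/C=C/C)[C@H]1[C@H](OC(=O)C(C)C)C[C@@]2(C)OC(C(=C)CO[Si](C)(C)C(C)(C)C)=CC2=O | intermediate
38 | [(2Z,4R,8R,9R,11R)-2-({[tert-butyl(dimethyl)silyl]oxy}methyl)-11-methyl-7-methylidene-6,12-dioxo-5,14-dioxatricyclo[9.2.1.0^{4,8}]tetradeca-1(13),2-dien-9-yl] 2-methylpropanoate | C=C1C(=O)O[C@@H]2/C=C(/CO[Si](C)(C)C(C)(C)C)C3=CC(=O)[C@@](C)(C[C@@H](OC(=O)C(C)C)[C@@H]12)O3 | intermediate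
39 | [(2Z,4R,8R,9R,11R)-2-(hydroxymethyl)-11-methyl-7-methylidene-6,12-dioxo-5,14-dioxatricyclo[9.2.1.0^{4,8}]tetradeca-1(13),2-dien-9-yl] 2-methylpropanoate | C=C1C(=O)O[C@@H]2/C=C(/CO)C3=CC(=O)[C@@](C)(C[C@@H](OC(=O)C(C)C)[C@@H]12)O3 | target

**Totals and risks**

Total step count: 22. Longest linear sequence: 12 steps (steps 1–5, 9–11, 19–22).

The three steps most likely to fail:

Step 20, the Mitsunobu inversion at a hindered carbinol whose neighbouring C7–H is allylic, so elimination or poor conversion can compete. The fallback sets out from 33 and 19 and comes back at 37. Bromide 33 is converted with Zn dust and Bu3SnCl in THF/aq. NH4Cl into (5R)-5-[(1E)-prop-1-en-1-yl]-3-[(tributylstannyl)methyl]furan-2(5H)-one F3. Addition of this stannane to 19 with BF3·OEt2 in CH2Cl2 at −78 °C goes through an open antiperiplanar transition state, which gives the syn adduct, the C8 epimer of 35, (8R)-alcohol F4, directly. Plain acylation with isobutyric anhydride, DMAP (cat.) and pyridine then gives 37 with retention, so no inversion is needed.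

Step 21, the ring-closing metathesis onto a conjugated 1,1-disubstituted alkene next to a bulky silyl ether in a strained bridged ring. The fallback sets out from 37 and comes back at 39. The silyl ether is removed first with HF·pyridine to give the free allylic alcohol F5. The ring is then closed as the last step on this smaller, hydroxyl-bearing diene with second-generation Grubbs catalyst RuCl2(H2IMes)(PCy3)(=CHPh) in refluxing CH2Cl2 at 0.5 mM, which gives 39 directly.

Step 16, the carboxylation through a dianion whose vinyllithium sits next to an allylic ether and could eliminate. The fallback sets out from 28 and comes back at 31. The carbinol is silylated (Et3SiCl, imidazole, CH2Cl2) to the triethylsilyl ether F1. Iodine–magnesium exchange with iPrMgCl·LiCl in THF at 0 °C and trapping with methyl chloroformate give the methyl (2Z)-dienoate F2. TsOH·H2O in MeOH then removes the silyl group and the freed hydroxyl closes onto the cis ester to give 31.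

**Further compounds**

F1 | step 16 | triethyl{[(2Z,4R,5E)-2-iodo-1-[(4-methoxyphenyl)methoxy]hepta-2,5-dien-4-yl]oxy}silane | C/C=C/[C@@H](O[Si](CC)(CC)CC)/C=C(\I)COCc1ccc(OC)cc1
F2 | step 16 | methyl (2Z,4R,5E)-2-{[(4-methoxyphenyl)methoxy]methyl}-4-[(triethylsilyl)oxy]hepta-2,5-dienoate | C/C=C/[C@@H](O[Si](CC)(CC)CC)/C=C(/COCc1ccc(OC)cc1)C(=O)OC
F3 | step 20 | (5R)-5-[(1E)-prop-1-en-1-yl]-3-[(tributylstannyl)methyl]furan-2(5H)-one | C/C=C/[C@H]1OC(=O)C(C[Sn](CCCC)(CCCC)CCCC)=C1
F4 | step 20 | (4R,5R)-4-{(1R)-2-[(2R)-5-(3-{[tert-butyl(dimethyl)silyl]oxy}prop-1-en-2-yl)-2-methyl-3-oxo-2,3-dihydrofuran-2-yl]-1-hydroxyethyl}-3-methylidene-5-[(1E)-prop-1-en-1-yl]oxolan-2-one | C=C1C(=O)O[C@H](/C=C/C)[C@H]1[C@H](O)C[C@@]2(C)OC(C(=C)CO[Si](C)(C)C(C)(C)C)=CC2=O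
F5 | step 21 | (1R)-2-[(2R)-5-(3-hydroxyprop-1-en-2-yl)-2-methyl-3-oxo-2,3-dihydrofuran-2-yl]-1-{(2R,3R)-4-methylidene-5-oxo-2-[(1E)-prop-1-en-1-yl]oxolan-3-yl}ethyl 2-methylpropanoate | C=C1C(=O)O[C@H](/C=C/C)[C@H]1[C@H](OC(=O)C(C)C)C[C@@]2(C)OC(C(=C)CO)=CC2=O
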